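**Plan**
Retrosynthesis: the ten allyl protecting groups go last; then both bonds from ring A to the carbocycle (C4–C4a and C8a–C1) are cut together, giving an aryl Grignard reagent from 4-bromo-1,2-bis(allyloxy)benzene and a 1-formylcyclopropane-1,2-dicarboxylate whose ring carbons are C1, C2, C3 and whose formyl carbon is C4. The cyclopropane is cut into a cinnamaldehyde and a bromomalonate, and the esters into danshensu.
Enabling feature: C4=C3–C2–C1 is a homoallyl array with C1 benzylic to a 4-oxygenated aryl ring, which is the opened form of a cyclopropylcarbinyl cation. C4a and C8a of ring A are each para to an oxygen (O-7 and O-6), so one can arrive as an aryl-metal carbon and its neighbour can act as the Friedel–Crafts nucleophile.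
Forward: protected danshensu → mixed bromomalonate → organocatalytic cyclopropanation → adjustment to the formyl diester → ring A added and the six-membered carbocycle closed in one flask → deallylation.
Stereochemistry: both acyloxy centres come from commercial (R)-danshensu; C2 from the prolinol silyl ether catalysed cyclopropanation; C1 is set by C2 in the ring closure (1,2-trans).

Key step: step 13

**Remarks**
- Abbreviations: Ar = 3,4-bis(allyloxy)phenyl; TMSE = 2-(trimethylsilyl)ethyl; Dan = (1R)-1-[(allyloxy)carbonyl]-2-[3,4-bis(allyloxy)phenyl]ethyl, the triallyl danshensu residue bound through its secondary oxygen.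
- Dihydronaphthalene numbering: C1 bears the pendant aryl, C2 and C3 the esters, C4 is the vinylic CH, C4a and C8a are the ring-fusion carbons.
- Remark on the chemistry: the quaternary cyclopropane carbon carrying two carbonyl groups forms as a mixture of epimers. It becomes sp2 in the key step, so both epimers converge and its configuration is left open in the SMILES.

**Route**

Step 1
Reactants: 1 sodium (2R)-3-(3,4-dihydroxyphenyl)-2-hydroxypropanoate (sodium danshensu)
Product: 2 allyl (2R)-3-[3,4-bis(allyloxy)phenyl]-2-hydroxypropanoate (Dan–OH)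
Conditions: allyl bromide, K2CO3, DMF, rt
Reagents that add atoms: allyl bromide C=CCBr
Why: Williamson-type O-alkylation in which carbonate deprotonates only the two phenols and the carboxylate is alkylated as such, so the secondary alcohol should stay free and the stereocentre untouched.

Step 2
Reactants: 3 Meldrum's acid (2,2-dimethyl-1,3-dioxane-4,6-dione); 4 2-(trimethylsilyl)ethanol
Product: 5 3-oxo-3-[2-(trimethylsilyl)ethoxy]propanoic acid
Conditions: toluene, 100 °C
Reagents that add atoms: none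
Why: Thermal alcoholysis of Meldrum's acid (acyl substitution with loss of acetone) should give the malonic half ester directly.

Step 3
Reactants: 2 Dan–OH; 5 3-oxo-3-[2-(trimethylsilyl)ethoxy]propanoic acid
Product: 6 Dan TMSE malonate
Conditions: DCC, DMAP (cat.), CH2Cl2, 0 °C → rt
Reagents that add atoms: none
Why: Steglich esterification should acylate the secondary alcohol under neutral conditions that do not epimerise the α-acyloxy ester.

Step 4
Reactants: 6 Dan TMSE malonate
Product: 7 Dan TMSE 2-bromomalonate (epimers at CHBr)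
Conditions: CBr4, DBU, THF, −78 → 0 °C
Reagents that add atoms: carbon tetrabromide BrC(Br)(Br)Br
Why: Base-mediated α-bromination of a malonate by halogen transfer from CBr4 (the Bingel way of making a bromomalonate), chosen because the enolate reacts with CBr4 while the electron-rich arene and the allyl groups should not.

Step 5
Reactants: 8 3,4-dihydroxybenzaldehyde
Product: 9 3,4-bis(allyloxy)benzaldehyde
Conditions: allyl bromide, K2CO3, DMF, 50 °C
Reagents that add atoms: allyl bromide C=CCBr
Why: Williamson ether synthesis on both phenols.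

Step 6
Reactants: 9 3,4-bis(allyloxy)benzaldehyde
Product: 10 (2E)-3-[3,4-bis(allyloxy)phenyl]prop-2-enal
Conditions: Ph3P=CHCHO, toluene, 80 °C
Reagents that add atoms: (triphenylphosphoranylidene)acetaldehyde O=CC=P(c1ccccc1)(c1ccccc1)c1ccccc1
Why: Wittig olefination with a stabilised formyl ylide should give the (E)-enal.

Step 7
Reactants: 10 (2E)-3-[3,4-bis(allyloxy)phenyl]prop-2-enal; 7 Dan TMSE 2-bromomalonate
Product: 11 1-Dan 1-TMSE (2S,3R)-3-Ar-2-formylcyclopropane-1,1-dicarboxylate
Conditions: (R)-α,α-diphenylprolinol trimethylsilyl ether (20 mol%), 2,6-lutidine, CH2Cl2, 0 °C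
Reagents that add atoms: none
Why: Iminium–enamine organocascade (Michael addition of the bromomalonate, then intramolecular enamine α-alkylation) in which the (R)-diarylprolinol silyl ether shields one face of the (E)-iminium ion, so the malonate should add to the other face, fixing C3 as R and, through the trans ring closure, C2 as S, while the quaternary carbon is not controlled.

Step 8
Reactants: 11 1-Dan 1-TMSE (2S,3R)-3-Ar-2-formylcyclopropane-1,1-dicarboxylate
Product: 12 (2S,3R)-3-Ar-cyclopropane-1,1,2-tricarboxylic acid 1-Dan 1-TMSE diester (free CO2H on C2)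
Conditions: NaClO2, NaH2PO4, 2-methyl-2-butene, t-BuOH/H2O, 0 °C → rt
Reagents that add atoms: sodium chlorite [Na+].[O-]Cl=O
Why: Pinnick oxidation (chlorite with a hypochlorite scavenger) should convert the aldehyde into the acid without epimerising C2 or opening the donor–acceptor cyclopropane.

Step 9
Reactants: 12 (2S,3R)-3-Ar-cyclopropane-1,1,2-tricarboxylic acid 1-Dan 1-TMSE diester; 2 Dan–OH
Product: 13 1,2-di-Dan 1-TMSE (2S,3R)-3-Ar-cyclopropane-1,1,2-tricarboxylate
Conditions: DCC, DMAP (cat.), CH2Cl2, 0 °C → rt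
Reagents that add atoms: none
Why: Steglich esterification should install the second danshensu ester on C2 under neutral conditions, since the cyclopropyl acid cannot epimerise by way of a ketene and the alcohol reacts with retention.

Step 10
Reactants: 13 1,2-di-Dan 1-TMSE (2S,3R)-3-Ar-cyclopropane-1,1,2-tricarboxylate
Product: 14 (2S,3R)-3-Ar-cyclopropane-1,1,2-tricarboxylic acid 1,2-di-Dan diester (free CO2H on C1)
Conditions: Bu4NF, THF, 0 °C → rt; dilute aq. HCl work-up
Reagents that add atoms: none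
Why: Fluoride-triggered fragmentation of the 2-(trimethylsilyl)ethyl ester (β-elimination to ethene and Me3SiF) should free only the carboxyl group on C1, since allyl and secondary alkyl esters do not respond to fluoride and no stereocentre is touched.

Step 11
Reactants: 14 (2S,3R)-3-Ar-cyclopropane-1,1,2-tricarboxylic acid 1,2-di-Dan diester
Product: 16 1,2-di-Dan (2S,3R)-3-Ar-1-formylcyclopropane-1,2-dicarboxylate, via acid chloride 15 (not isolated)
Conditions: 1-chloro-N,N,2-trimethylprop-1-en-1-amine, CH2Cl2, 0 °C; then LiAlH(O-t-Bu)3, THF, −78 °C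
Reagents that add atoms: none
Why: Neutral acid chloride formation with an α-chloroenamine followed by partial reduction with the hindered hydride LiAlH(O-t-Bu)3 should stop at the aldehyde and leave the esters alone at −78 °C, and the acid chloride has no α-hydrogen, so no ketene can form.

Step 12
Reactants: 17 4-bromobenzene-1,2-diol
Product: 18 4-bromo-1,2-bis(allyloxy)benzene
Conditions: allyl bromide, K2CO3, DMF, rt
Reagents that add atoms: allyl bromide C=CCBr
Why: Williamson ether synthesis on both phenols.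

Step 13
Reactants: 16 1,2-di-Dan (2S,3R)-3-Ar-1-formylcyclopropane-1,2-dicarboxylate; 18 4-bromo-1,2-bis(allyloxy)benzene
Product: 21 deca-O-allylrabdosiin [di-Dan (1R,2S)-6,7-bis(allyloxy)-1-Ar-1,2-dihydronaphthalene-2,3-dicarboxylate], via aryl Grignard reagent 19 (not isolated), via cyclopropyl carbinol 20 (not isolated)
Conditions: 18, Mg, THF, rt; then 16, CH2Cl2, −78 °C; then CF3CO2H, −78 → 0 °C
Reagents that add atoms: none
Why: Grignard reagent 19 should add to the only aldehyde of 16 (carbonyl addition, far faster than ester attack at −78 °C) and so make the C4–C4a bond; acid then ionises the p-alkoxybenzylic carbinol 20 to a cyclopropylcarbinyl cation, which opens to the homoallyl cation by breaking the C3–C1 bond, giving the C3=C4 double bond and a benzylic cation at C1 stabilised by the 4-allyloxy group of the pendant ring. The closest known reaction type is the acid-mediated ring-opening benzannulation of aryl(2-arylcyclopropyl)methanols to 1-aryl-1,2-dihydronaphthalenes (cyclopropylcarbinyl–homoallyl rearrangement ended by a Friedel–Crafts alkylation). The six-membered carbocycle (C1, C2, C3, C4, C4a, C8a) closes by electrophilic aromatic substitution of C8a on the C1 cation, a 6-exo-trig closure with respect to the quinone-methide-like C1=aryl bond. C2 is carried unchanged from the cyclopropane, and the new stereocentre C1 is set by it, ring A attacking the cation face anti to the C2 ester so that aryl and ester should end up trans (1R,2S). The step needs cleavage of C3–C1 and not C3–C2 (secured by the donor aryl on C1 against the ester on C2), closure at the ring A carbon para to an allyloxy group and not between the substituents (secured by sterics and the para oxygen), and the C3=C4 geometry with ring A cis to C2 (the more stable cinnamate geometry, reached because cation opening is reversible and only this isomer can cyclise).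

Step 14
Reactants: 21 deca-O-allylrabdosiin
Product: 22 rabdosiin, (1R,2S) ring configuration with two (R)-danshensu esters
Conditions: Pd(PPh3)4 (cat.), morpholine, THF, rt, argon; dilute aq. HCl work-up
Reagents that add atoms: none
Why: Tsuji–Trost-type deallylation, in which Pd(PPh3)4 ionises each allyl ether and ester to a π-allyl complex that morpholine captures, is neutral and non-reductive and should leave the C3=C4 double bond and all four stereocentres untouched.

**Compound list**
1 | sodium (2R)-3-(3,4-dihydroxyphenyl)-2-hydroxypropanoate | O[C@H](Cc1ccc(O)c(O)c1)C(=O)[O-].[Na+] | starting material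
2 | allyl (2R)-3-[3,4-bis(allyloxy)phenyl]-2-hydroxypropanoate (Dan–OH) | O[C@H](Cc1ccc(OCC=C)c(OCC=C)c1)C(=O)OCC=C | intermediate
3 | Meldrum's acid | CC1(C)OC(=O)CC(=O)O1 | starting material
4 | 2-(trimethylsilyl)ethanol | C[Si](C)(C)CCO | starting material
5 | 3-oxo-3-[2-(trimethylsilyl)ethoxy]propanoic acid | OC(=O)CC(=O)OCC[Si](C)(C)C | intermediate
6 | Dan TMSE malonate | C[Si](C)(C)CCOC(=O)CC(=O)O[C@H](Cc1ccc(OCC=C)c(OCC=C)c1)C(=O)OCC=C | intermediate
7 | Dan TMSE 2-bromomalonate | C[Si](C)(C)CCOC(=O)C(Br)C(=O)O[C@H](Cc1ccc(OCC=C)c(OCC=C)c1)C(=O)OCC=C | intermediate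
8 | 3,4-dihydroxybenzaldehyde | O=Cc1ccc(O)c(O)c1 | starting material
9 | 3,4-bis(allyloxy)benzaldehyde | O=Cc1ccc(OCC=C)c(OCC=C)c1 | intermediate
10 | (2E)-3-[3,4-bis(allyloxy)phenyl]prop-2-enal | O=C/C=C/c1ccc(OCC=C)c(OCC=C)c1 | intermediate
11 | 1-Dan 1-TMSE (2S,3R)-3-Ar-2-formylcyclopropane-1,1-dicarboxylate | O=C[C@H]1[C@H](c2ccc(OCC=C)c(OCC=C)c2)C1(C(=O)OCC[Si](C)(C)C)C(=O)O[C@H](Cc1ccc(OCC=C)c(OCC=C)c1)C(=O)OCC=C | intermediate
12 | (2S,3R)-3-Ar-cyclopropane-1,1,2-tricarboxylic acid 1-Dan 1-TMSE diester | OC(=O)[C@H]1[C@H](c2ccc(OCC=C)c(OCC=C)c2)C1(C(=O)OCC[Si](C)(C)C)C(=O)O[C@H](Cc1ccc(OCC=C)c(OCC=C)c1)C(=O)OCC=C | intermediate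
13 | 1,2-di-Dan 1-TMSE (2S,3R)-3-Ar-cyclopropane-1,1,2-tricarboxylate | O=C(O[C@H](Cc1ccc(OCC=C)c(OCC=C)c1)C(=O)OCC=C)[C@H]1[C@H](c2ccc(OCC=C)c(OCC=C)c2)C1(C(=O)OCC[Si](C)(C)C)C(=O)O[C@H](Cc1ccc(OCC=C)c(OCC=C)c1)C(=O)OCC=C | intermediate
14 | (2S,3R)-3-Ar-cyclopropane-1,1,2-tricarboxylic acid 1,2-di-Dan diester | O=C(O[C@H](Cc1ccc(OCC=C)c(OCC=C)c1)C(=O)OCC=C)[C@H]1[C@H](c2ccc(OCC=C)c(OCC=C)c2)C1(C(=O)O)C(=O)O[C@H](Cc1ccc(OCC=C)c(OCC=C)c1)C(=O)OCC=C | intermediate
15 | 1,2-di-Dan (2S,3R)-3-Ar-1-(chlorocarbonyl)cyclopropane-1,2-dicarboxylate | O=C(O[C@H](Cc1ccc(OCC=C)c(OCC=C)c1)C(=O)OCC=C)[C@H]1[C@H](c2ccc(OCC=C)c(OCC=C)c2)C1(C(=O)Cl)C(=O)O[C@H](Cc1ccc(OCC=C)c(OCC=C)c1)C(=O)OCC=C | intermediate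
16 | 1,2-di-Dan (2S,3R)-3-Ar-1-formylcyclopropane-1,2-dicarboxylate | O=C(O[C@H](Cc1ccc(OCC=C)c(OCC=C)c1)C(=O)OCC=C)[C@H]1[C@H](c2ccc(OCC=C)c(OCC=C)c2)C1(C=O)C(=O)O[C@H](Cc1ccc(OCC=C)c(OCC=C)c1)C(=O)OCC=C | intermediate
17 | 4-bromobenzene-1,2-diol | Oc1ccc(Br)cc1O | starting material
18 | 4-bromo-1,2-bis(allyloxy)benzene | Brc1ccc(OCC=C)c(OCC=C)c1 | intermediate
19 | [3,4-bis(allyloxy)phenyl]magnesium bromide | Br[Mg]c1ccc(OCC=C)c(OCC=C)c1 | intermediate
20 | 1,2-di-Dan (2S,3R)-3-Ar-1-[Ar(hydroxy)methyl]cyclopropane-1,2-dicarboxylate (carbinol epimers) | O=C(O[C@H](Cc1ccc(OCC=C)c(OCC=C)c1)C(=O)OCC=C)[C@H]1[C@H](c2ccc(OCC=C)c(OCC=C)c2)C1(C(O)c1ccc(OCC=C)c(OCC=C)c1)C(=O)O[C@H](Cc1ccc(OCC=C)c(OCC=C)c1)C(=O)OCC=C | intermediate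
21 | deca-O-allylrabdosiin, di-Dan (1R,2S)-6,7-bis(allyloxy)-1-Ar-1,2-dihydronaphthalene-2,3-dicarboxylate | O=C(O[C@H](Cc1ccc(OCC=C)c(OCC=C)c1)C(=O)OCC=C)C1=Cc2cc(OCC=C)c(OCC=C)cc2[C@@H](c2ccc(OCC=C)c(OCC=C)c2)[C@@H]1C(=O)O[C@H](Cc1ccc(OCC=C)c(OCC=C)c1)C(=O)OCC=C | intermediate
22 | rabdosiin | O=C(O[C@H](Cc1ccc(O)c(O)c1)C(=O)O)C1=Cc2cc(O)c(O)cc2[C@@H](c2ccc(O)c(O)c2)[C@@H]1C(=O)O[C@H](Cc1ccc(O)c(O)c1)C(=O)O | target

**Step count and risks**
Total steps: 14. Longest linear sequence: 10 steps (1, 3, 4, 7, 8, 9, 10, 11, 13, 14).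

Step 13 (key step). What may go wrong: the C1 benzylic cation may lose the C2 proton (E1 elimination to a bis(arylidene)succinate diene); the cyclopropane may open to the alkene isomer that cannot cyclise and be trapped by trifluoroacetate; or the Grignard reagent may attack the activated esters. The fallback sets out from 16 and 18 and returns at 21. The Grignard addition is quenched with aqueous NH4Cl and carbinol 20 is isolated and oxidised with Dess–Martin periodinane in CH2Cl2 to the aryl cyclopropyl ketone F1. Catalytic Sc(OTf)3 in CH2Cl2 should open this doubly activated donor–acceptor cyclopropane to a chelated β-keto ester enolate and the C1 benzylic cation, onto which ring A closes to give the 4-oxotetralin F2; this is the known rearrangement of aryl cyclopropyl ketones to 4-aryl-1-tetralones, and because the enolate is held by chelation no alkene geometry has to be right. NaBH4 in THF/MeOH at −20 °C should reduce the ketone to the hydroxy ester F3, and p-TsOH in toluene should dehydrate it to 21.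

Step 11. What may go wrong: over-reduction of the acid chloride, or ring expansion of the labile formyl cyclopropane to a dihydrofuran (Cloke–Wilson rearrangement) on handling. The fallback sets out from 14 and returns at 16. Acid 14 is converted with isobutyl chloroformate and N-methylmorpholine (THF, −15 °C) into the mixed anhydride F4, which NaBH4 (THF/H2O, −15 °C) should reduce fully to the hydroxymethyl cyclopropane F5. F5 is oxidised at once with Dess–Martin periodinane (NaHCO3, CH2Cl2, 0 °C) and crude 16 is taken straight into step 13.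

Step 14. What may go wrong: C-allylation of the liberated catechol rings by the π-allylpalladium intermediates, incomplete tenfold cleavage, or air oxidation of the product. The fallback sets out from 21 and returns at 22. All ten allyl groups are first isomerised to (E)-prop-1-enyl groups with hydrogen-activated [Ir(cod)(PMePh2)2]PF6 in THF, giving the deca(prop-1-enyl) compound F6. The enol ethers and enol esters are then hydrolysed with dilute HCl in aqueous acetone under argon, which generates no electrophilic allyl species.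

Further compounds
F1 | step 13 | 1,2-di-Dan (2S,3R)-3-Ar-1-[3,4-bis(allyloxy)benzoyl]cyclopropane-1,2-dicarboxylate | O=C(O[C@H](Cc1ccc(OCC=C)c(OCC=C)c1)C(=O)OCC=C)[C@H]1[C@H](c2ccc(OCC=C)c(OCC=C)c2)C1(C(=O)c1ccc(OCC=C)c(OCC=C)c1)C(=O)O[C@H](Cc1ccc(OCC=C)c(OCC=C)c1)C(=O)OCC=C
F2 | step 13 | di-Dan (1R,2S)-6,7-bis(allyloxy)-1-Ar-4-oxo-1,2,3,4-tetrahydronaphthalene-2,3-dicarboxylate (C3 not defined) | O=C(O[C@H](Cc1ccc(OCC=C)c(OCC=C)c1)C(=O)OCC=C)C1C(=O)c2cc(OCC=C)c(OCC=C)cc2[C@@H](c2ccc(OCC=C)c(OCC=C)c2)[C@@H]1C(=O)O[C@H](Cc1ccc(OCC=C)c(OCC=C)c1)C(=O)OCC=C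
F3 | step 13 | di-Dan (1R,2S)-6,7-bis(allyloxy)-1-Ar-4-hydroxy-1,2,3,4-tetrahydronaphthalene-2,3-dicarboxylate (C3 and C4 not defined) | O=C(O[C@H](Cc1ccc(OCC=C)c(OCC=C)c1)C(=O)OCC=C)C1C(O)c2cc(OCC=C)c(OCC=C)cc2[C@@H](c2ccc(OCC=C)c(OCC=C)c2)[C@@H]1C(=O)O[C@H](Cc1ccc(OCC=C)c(OCC=C)c1)C(=O)OCC=C
F4 | step 11 | mixed isobutyl carbonic anhydride of acid 14 | O=C(O[C@H](Cc1ccc(OCC=C)c(OCC=C)c1)C(=O)OCC=C)[C@H]1[C@H](c2ccc(OCC=C)c(OCC=C)c2)C1(C(=O)OC(=O)OCC(C)C)C(=O)O[C@H](Cc1ccc(OCC=C)c(OCC=C)c1)C(=O)OCC=C
F5 | step 11 | 1,2-di-Dan (2S,3R)-3-Ar-1-(hydroxymethyl)cyclopropane-1,2-dicarboxylate | O=C(O[C@H](Cc1ccc(OCC=C)c(OCC=C)c1)C(=O)OCC=C)[C@H]1[C@H](c2ccc(OCC=C)c(OCC=C)c2)C1(CO)C(=O)O[C@H](Cc1ccc(OCC=C)c(OCC=C)c1)C(=O)OCC=C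
F6 | step 14 | deca-O-[(E)-prop-1-enyl]rabdosiin | O=C(O[C@H](Cc1ccc(O/C=C/C)c(O/C=C/C)c1)C(=O)O/C=C/C)C1=Cc2cc(O/C=C/C)c(O/C=C/C)cc2[C@@H](c2ccc(O/C=C/C)c(O/C=C/C)c2)[C@@H]1C(=O)O[C@H](Cc1ccc(O/C=C/C)c(O/C=C/C)c1)C(=O)O/C=C/C
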